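## Structural features

The target is a 14,15-dinorlabdane: a trans-fused decalin (ring A: C1–C5 and C10; ring B: C5–C10) with an exocyclic C8=C17 methylene group, a 3-oxobutyl chain (C11, C12, C13, C16) on C9 and the angular C20 methyl group on C10. Ring A carries an equatorial 2α-hydroxyl and the quaternary C4 with the 18-methyl group (α) and the axial 19-acetoxymethyl group (β); ring B carries an axial, allylic 7α-hydroxyl. Four of the six stereocentres are contiguous (C4–C5–C10–C9): two quaternary carbons (C4, C10) in a 1,3-relationship whose β substituents C19 and C20 are syn-diaxial, each flanked by a tertiary CH (C5, C9) with its hydrogen α. Fragile points are: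
- the allylic alcohol beside the exocyclic alkene (ionisation, over-oxidation to the enone);
- the primary acetate beside two free secondary alcohols (they must be told apart by protecting groups, and the acetate tolerates neither dissolving metals nor organometallic reagents);
- the C13 ketone, which is 1,5 to C8 and closes by aldol reaction whenever C8 is a ketone;
- every ring A intermediate with a silyloxy group β to a ketone (E1cB loss of silanol).

The real difficulty is the trans-fused C4–C5–C10–C9 array. C10 must receive its methyl group syn to the axial C19 group. C5 and C9 must carry their carbon substituents on the same face as the axial groups of the neighbouring quaternary carbons, whereas an electrophile attacking C5 or C9 enters anti to those groups. The key step uses the fact that C9, C10 and C20 can be tied into a cyclopropane conjugated with a C8 ketone: a carbenoid at C9, tethered to C5 of ring A, adds to an exocyclic C10=C20 alkene, closes ring B and fixes C10. Later reductive cleavage of C9–C20 releases the methyl group and a regiodefined C8–C9 enolate.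

## Logic of the disconnections

**35 from 34 and 33 (C7–O and the last silyl group).** The axial allylic C7–O bond and the O–Si bond at C2 are cut first. The 7α-hydroxyl is the most fragile group and is best made last by allylic C–H oxidation of the C8(17) alkene of 33. This removes a stereocentre and an acid- and oxidation-sensitive alcohol from every earlier intermediate. The forward step must oxidise C7 and not the tertiary C9–H, deliver oxygen to the α face and stop at the alcohol; the final desilylation must spare acetate and allylic alcohol.

**33 from 32 and 31 (acyl group on O19).** The acetate is exchanged for a triethylsilyl ether, because an ester on C19 would not survive the reducing metal and the organometallic reagents used earlier. One protecting group can then be carried from the ring A stage. The demand is that the primary triethylsilyl ether is cleaved beside the secondary tert-butyldimethylsilyl ether at C2.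

**31 from 30 and 29 (C13–C16 and C8=C17).** C16 is removed by writing the methyl ketone as a thioester, and the C8 methylene group as a ketone. With C13 at the acid level, C8 is the only ketone in 29, so no choice between two ketones is needed and no 1,5-diketone with its aldol tendency appears. The forward steps need a non-basic methylenation of a hindered ketone whose α-carbon C9 is a stereocentre, and an acyl substitution that stops at the ketone.

**29 from 25 and 27 (C11–C12 and C9–H); 27 from 26.** The chain is cut between C11 and C12, which leaves an exocyclic enone, and the C9–H bond is formed in the same step by protonation of the C8–C9 enolate. The reason is stereochemical: a carbon electrophile would attack that enolate anti to the axial C20 methyl and put the chain on the α face, whereas a proton arriving anti to C20 leaves the chain β. The forward step needs 1,4-addition at the exocyclic carbon and α-face protonation; 27 is one step from 26.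

**25 from 21 (C9–C11, with C9–C20 reconnected).** Removing C11 leaves the C8–C9 enolate of the angularly methylated decalone. This enolate cannot be made from the ketone, which enolises toward C7, but it is what reductive opening of a C9–C10–C20 cyclopropyl ketone gives. Reconnecting C9 to C20 turns the angular methyl group and the regiochemistry problem into one strained ring. The forward step must cleave C9–C20 and not C9–C10, and trap the enolate before proton exchange.

**21 from 20 (C9–C10 and C9–C20; the key step).** Both cyclopropane bonds to C9 are cut. This opens ring B and the three-membered ring and leaves ring A with an exocyclic C10=C20 alkene and a diazomethyl ketone on a two-carbon arm at C5. Two rings, two C–C bonds and two stereocentres (C9, C10) disappear at once, and the hardest centre, C10, becomes an sp2 carbon. The forward step must deliver the carbenoid to the α face of the alkene and prefer the alkene to nearby C–H bonds.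

**20 from 18 and 17 (C8–C9).** The diazoketone is cut at the acyl–carbon bond to a carboxylic acid and a one-carbon diazo nucleophile; the acid comes from its methyl ester. The demand is an acid activation that spares the acid-labile triethylsilyl ether.

**17 from 16, 15 and 14 (C10=C20, O–Si, C19–O).** The exocyclic alkene goes back to the C10 ketone that was needed to build C4 and C5. The C19 oxygen is traded for silicon, because C19 is best introduced as a nucleophile and a silylmethyl group is the hydroxymethyl nucleophile that adds conjugately. The forward sequence must oxidise the C–Si bond while no alkene is present, and must methylenate without base, since C5 is α and the C2 silyloxy group β to the ketone.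

**14 from 11 and 12 (C6–C7 and C5–H).** As at C9, the chain is cut one carbon out from the ring so that the last bond formed at C5 is C–H. Protonation of the C10–C5 enolate anti to the axial C19 group gives the cis relationship of chain and C19 that alkylation at C5 would not give. What remains is an α-methylene ketone and a two-carbon ester nucleophile.

**11 from 8 (C5=C6).** The methylene carbon is removed to give the enol ether whose double bond marks C5 as the nucleophilic carbon. The forward step needs a one-carbon electrophile that reacts at a neopentyl position and can then be eliminated.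

**8 from 7 (C4–C19).** Conjugate disconnection of the silylmethyl group from the β-carbon gives a β-methyl enone. The quaternary C4 then arises by addition trans to the silyloxy group at C2, which is the required relative configuration. The forward step must be a 1,4-addition to a β,β-disubstituted enone with the enolate trapped on the C5 side.

**7 from 6 and 5 (C4–C18 and the position of the carbonyl).** The methyl group is removed through the retron of an oxidative 1,3-transposition: a tertiary allylic alcohol from 1,2-addition of a methyl nucleophile to an unsubstituted enone. This leads to a 5-silyloxycyclohexenone with one stereocentre.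

**5 from 3, 2 and 1 (C=C and symmetry).** The enone is the elimination product of a β-acetoxy ketone, and 3 is a desymmetrised form of the meso diol 2, the mono-silyl ether of 1. The single stereocentre that controls all others is thus drawn from an achiral triol, and the demand falls on the enantiotopic-group selectivity of the acylation.

## Other disconnections considered

**Alternative 1:** Cut C4–C5 and C9–C10 together, so that both rings come from the acyclic polyene β-keto ester A1.
- Forward key step: Mn(OAc)3 would oxidise the α-methyl β-keto ester to the C4 radical; 6-endo closure gives ring A and a tertiary C10 radical; a second 6-endo closure onto the C8=C9 alkene gives ring B; Cu(OAc)2 oxidises the C8 radical to the exocyclic alkene of A2.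
- In favour: two rings, the four contiguous centres C4, C5, C9, C10, the trans fusion and the C8(17) alkene would arise in one step, with the ketalised side chain already present. In ring construction and in step economy up to the decalin this is better than the chosen plan, which needs about fifteen steps to reach 21. A radical cascade is also less sensitive to crowding at C4 and C10 than the ionic additions used here.
- Against, for this target: A2 has its ring A oxygen at C3 and C19 at the ester level, whereas the target needs a 2α-hydroxyl, an unfunctionalised C3 and a C19 CH2OAc group. A 1,2-transposition of oxygen with control of C2, plus reduction of a hindered ester beside alkene and ketal, would add about six steps and new selectivity problems. The absolute configuration would rest on a stoichiometric ester auxiliary acting on a flexible cascade, and the oxidative termination could also give endocyclic alkenes.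
- Comparison: superior for a 3-oxygenated labdane, inferior for this 2-oxygenated one. The chosen plan starts with the C2 oxygen in place and sets each centre in a separate, controllable event.

**Alternative 2:** Cut C3–C4, closing ring A last on the ring B ketone A3, which carries the C9 chain, the C10 methyl group, a C1–C3 arm ending in a Z-vinyl iodide and a 2-(silyloxymethyl)vinyl group on C5.
- Forward key step: Pd(OAc)2/PPh3 would insert into the C3–I bond; 6-exo carbopalladation of the C4=C18 alkene forms C3–C4 and the quaternary C4; HCO2Na reduces the neopentyl C18–Pd bond, which has no β-hydrogen, to the methyl group of A4.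
- In favour: the quaternary carbon forms under catalytic, sterically tolerant conditions, at least the equal of the copper-catalysed conjugate addition used here for C4. The C8 ketone and the protected chain are already present, so the end game would equal ours.
- Against: A4 has a C2=C3 alkene, and nothing in the ring biases the regiochemistry (C2 against C3) or the face of the hydration needed for the 2α-hydroxyl. The configuration at C4 depends on which face of the 1,1-disubstituted alkene the vinylpalladium attacks, and the required isomer puts the CH2OSi group syn-diaxial to C20. A3 itself needs C5, C9 and C10 set on ring B beforehand, with absolute configuration relayed from a terpene whose surplus carbons must be excised.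
- Comparison: bond construction at C4 is equal or better; control of the C2 and C4 configurations is weaker; the sequence would probably not be shorter.

**Alternative 3:** Cut C8–C9 and C11–C12 in a [2+2] sense, so that ring B and the chain come from the dioxinone A5, in which ring A already bears the quaternary C10 (methyl and vinyl).
- Forward key step: irradiation would add the dioxinone C8=C12 alkene across the vinyl group (C8–C9 and C11–C12); K2CO3 in methanol then opens the dioxinone and cleaves C8–C12 by retro-aldol reaction to the 8-oxo ester A6.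
- In favour: ring B, the C8 ketone, the C9 centre and the three-carbon chain come from one two-stage operation. A6 is the methyl ester analogue of 29, so protecting groups and end game are equal to ours, and the chain arrives without a separate methylenation and Michael sequence, which is better step economy after ring A.
- Against: the hard problem moves into the precursor. C10 must be built as a quaternary stereocentre on ring A, 1,3 to quaternary C4 and syn-diaxial with C19, by intermolecular chemistry with no tether to help; this is what the carbenoid tether solves in the chosen plan. The regiochemistry of the photocycloaddition (straight against crossed) and the C9 configuration are not secured by the substrate, although C9 could equilibrate after the retro-aldol step. Throughput of the photochemical step is a further cost.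
- Comparison: equal in end game, better in step count after ring A, worse in control of C10, the centre that defines the problem.

Key step: step 14

Remark 1: labdane numbering is used for all intermediates, also monocyclic ones (ring A = C1–C5 and C10; C18 = α-methyl and C19 = β-CH2 on C4); α and β refer to the target drawn with C20 β.

Remark 2: in step 2 the lipase is assumed to acetylate the hydroxyl on the (R)-configured carbon of 2, the usual preference of lipases for secondary alcohols; the opposite case is treated after the compound list.

## Route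

Step 1
Reactants: 1 cis,cis-cyclohexane-1,3,5-triol
Product: 2 all-cis-5-(tert-butyldimethylsilyloxy)cyclohexane-1,3-diol (meso)
Conditions: TBSCl (0.9 equiv), imidazole, DMF, 0 °C → rt
Reagents that add atoms: tert-butyldimethylsilyl chloride, CC(C)(C)[Si](C)(C)Cl
Why: Corey silylation of one of three equivalent hydroxyls; a deficit of silyl chloride limits bis-silylation, unreacted 1 is recovered, and 2 is meso, so no stereochemistry is decided here.

Step 2
Reactants: 2 all-cis-5-(tert-butyldimethylsilyloxy)cyclohexane-1,3-diol
Product: 3 (1R,3S,5S)-3-hydroxy-5-(tert-butyldimethylsilyloxy)cyclohexyl acetate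
Conditions: Candida antarctica lipase B (immobilised), vinyl acetate, t-BuOMe, rt
Reagents that add atoms: vinyl acetate, C=COC(C)=O
Why: Lipase-catalysed irreversible transesterification desymmetrises the meso diol by acetylating one enantiotopic hydroxyl (the one on the (R)-configured carbon); this fixes the absolute configuration of the carbon that becomes C2 and thereby of all later centres.

Step 3
Reactants: 3 (1R,3S,5S)-3-hydroxy-5-(tert-butyldimethylsilyloxy)cyclohexyl acetate
Product: 5 (R)-5-(tert-butyldimethylsilyloxy)cyclohex-2-en-1-one, via acetoxy ketone 4 (not isolated)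
Conditions: Dess–Martin periodinane, NaHCO3, CH2Cl2, rt; then Et3N, 0 °C
Reagents that add atoms: none
Why: Dess–Martin oxidation gives the β-acetoxy ketone, which loses acetic acid by E1cB elimination on brief contact with Et3N; the silyloxy-bearing centre is not touched.

Step 4
Reactants: 5 (R)-5-(tert-butyldimethylsilyloxy)cyclohex-2-en-1-one
Product: 6 (5R)-5-(tert-butyldimethylsilyloxy)-1-methylcyclohex-2-en-1-ol (both C1 epimers)
Conditions: MeLi, Et2O, −78 °C
Reagents that add atoms: methyllithium, [Li]C
Why: 1,2-Addition of an organolithium reagent to the enone carbonyl; the new carbinol centre disappears in step 5, so its configuration does not matter.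

Step 5
Reactants: 6 (5R)-5-(tert-butyldimethylsilyloxy)-1-methylcyclohex-2-en-1-ol
Product: 7 (S)-5-(tert-butyldimethylsilyloxy)-3-methylcyclohex-2-en-1-one
Conditions: pyridinium chlorochromate [C5H5NH][CrO3Cl], 4 Å molecular sieves, CH2Cl2, rt
Reagents that add atoms: pyridinium chlorochromate, [O-][Cr](=O)(=O)Cl.c1cc[nH+]cc1
Why: Babler–Dauben oxidative 1,3-transposition: the chromate ester of the tertiary allylic alcohol undergoes a [3,3]-shift and the secondary allylic chromate is oxidised, which puts the methyl group on the β-carbon (C4) and the carbonyl on the future C10; the carbonyl oxygen comes from the chromate.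

Step 6
Reactants: 7 (S)-5-(tert-butyldimethylsilyloxy)-3-methylcyclohex-2-en-1-one
Product: 8 ring A trimethylsilyl enol ether (C10=C5; 2α-OTBS; 4α-methyl; 4β-[(dimethylphenylsilyl)methyl])
Conditions: PhMe2SiCH2MgCl, CuI (10 mol%), Me3SiCl, THF, −78 → −40 °C; Et3N quench
Reagents that add atoms: (dimethylphenylsilyl)methylmagnesium chloride, C[Si](C)(C[Mg]Cl)c1ccccc1; chlorotrimethylsilane, C[Si](C)(C)Cl
Why: Copper-catalysed, Me3SiCl-accelerated conjugate addition of a silylmethyl Grignard reagent (a hydroxymethyl anion equivalent) to a β-methyl enone; axial attack anti to the pseudo-equatorial silyloxy group places C19 trans to the C2 oxygen and creates quaternary C4, and silylation traps the enolate regiospecifically toward C5.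

Step 7
Reactants: 8 ring A trimethylsilyl enol ether
Product: 11 5-methylene ring A ketone (C10=O; C5=C6; 2α-OTBS; 4β-CH2SiMe2Ph), via Mannich base 9 (not isolated), via methiodide 10 (not isolated)
Conditions: CH2=NMe2+ I− (Eschenmoser's salt), CH2Cl2, rt; then MeI, Et2O, rt; then NaHCO3 (aq), CH2Cl2, rt
Reagents that add atoms: N,N-dimethylmethyleneiminium iodide, C=[N+](C)C.[I-]
Why: Mannich reaction of the silyl enol ether with Eschenmoser's salt, N-methylation and β-elimination of trimethylamine give the α-methylene ketone; C6 is attached to C5 without committing the C5 configuration, and the base is too mild to expel the β-silyloxy group.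

Step 8
Reactants: 11 5-methylene ring A ketone; 12 1-(tert-butyldimethylsilyloxy)-1-methoxyethene
Product: 14 ring A keto ester (C10=O; 5α-H; 5β-CH2CH2CO2Me; 2α-OTBS; 4β-CH2SiMe2Ph), via silyl enol ether 13 (not isolated)
Conditions: Sc(OTf)3 (5 mol%), CH2Cl2, −78 °C; then Bu4NF, AcOH, THF, −78 °C
Reagents that add atoms: none
Why: Lewis-acid-catalysed Mukaiyama–Michael addition of the ketene silyl acetal to the unhindered exocyclic carbon C6; fluoride and acetic acid then protonate the C10–C5 enolate kinetically on the α face, anti to the axial C19 substituent on C4, so H5 becomes α and the chain β, cis to C19, which alkylation at C5 would not give.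

Step 9
Reactants: 14 ring A keto ester
Product: 15 ring A hydroxy keto ester (19-OH)
Conditions: KBr, AcOOH, NaOAc, AcOH, 0 °C → rt
Reagents that add atoms: peracetic acid, CC(=O)OO
Why: Fleming–Tamao oxidation: ipso-bromodesilylation of the phenyl group, then peracid-induced 1,2-shift of C19 from silicon to oxygen with retention; the acetate buffer protects the silyl ether and no alkene is present to compete for the peracid.

Step 10
Reactants: 15 ring A hydroxy keto ester
Product: 16 ring A keto ester with 19-OSiEt3
Conditions: Et3SiCl, imidazole, CH2Cl2, 0 °C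
Reagents that add atoms: chlorotriethylsilane, CC[Si](Cl)(CC)CC
Why: Silylation of the neopentyl primary alcohol; the triethylsilyl ether is orthogonal to the secondary tert-butyldimethylsilyl ether and later shields the β face at C10.

Step 11
Reactants: 16 ring A keto ester with 19-OSiEt3
Product: 17 methyl 3-(ring A)propanoate with exocyclic C10=C20 (5α-H; 2α-OTBS; 19-OSiEt3)
Conditions: Zn, CH2Br2, TiCl4, THF/CH2Cl2, 0 °C → rt
Reagents that add atoms: dibromomethane, BrCBr
Why: Takai–Lombardo methylenation with a gem-dimetallic zinc/titanium reagent; it is non-basic, so C5 (α to the ketone) does not epimerise and the β-silyloxy group is not eliminated, and the ester is not attacked.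

Step 12
Reactants: 17 methylene ester
Product: 18 3-(ring A)propanoic acid (C8 acid)
Conditions: LiOH, THF/MeOH/H2O, rt; then dilute HCl to pH 4–5, 0 °C
Reagents that add atoms: lithium hydroxide, [Li+].[OH-]
Why: Saponification of the methyl ester; no epimerisable centre is left, and the hindered primary triethylsilyl ether tolerates aqueous LiOH and a brief cold acidification.

Step 13
Reactants: 18 C8 acid
Product: 20 diazoketone (C9 diazomethyl ketone on the C6–C7 arm of ring A), via mixed anhydride 19 (not isolated)
Conditions: i-BuOCOCl, Et3N, THF, −15 °C; then CH2N2, Et2O, 0 °C → rt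
Reagents that add atoms: diazomethane, C=[N+]=[N-]
Why: Activation as the mixed carbonic anhydride avoids HCl, so the triethylsilyl ether survives; C-acylation of diazomethane at the more electrophilic acyl carbon (first stage of the Arndt–Eistert sequence) gives the diazomethyl ketone.

Step 14
Reactants: 20 diazoketone
Product: 21 tricyclic cyclopropyl ketone (C8=O; C9–C10–C20 cyclopropane; 5α-H; 2α-OTBS; 19-OSiEt3)
Conditions: Rh2(OAc)4 (1 mol%), CH2Cl2, rt, slow addition of 20 at high dilution
Reagents that add atoms: none
Why: Rh2(OAc)4 converts the diazoketone, with loss of N2, into an electrophilic rhodium carbenoid at C9, which adds to the electron-rich 1,1-disubstituted C10=C20 alkene in a concerted but asynchronous [2+1] step in which the bond to the terminal C20 leads. The closest known reaction type is the intramolecular cyclopropanation of 1-diazoalk-6-en-2-ones to bicyclo[4.1.0]heptan-2-ones, including additions to exocyclic methylene groups. Ring B closes in the exo mode through C9–C10, the arm C6–C7–C8–C9 spanning C5 and C10, and the cyclopropane closes through the second bond C9–C20. At C10 the carbenoid must arrive on the α face so that C9 becomes equatorial and C20 axial (β); the axial C19 triethylsilyloxymethyl group on C4 is 1,3-diaxial to the β lobe of the alkene and blocks that face, and the equatorial C5–C6 bond lets the arm reach C10 through a chair-like, trans-decalin-like transition state. The configuration at C9 follows from the suprafacial addition, because the cyclopropane can only be cis-fused to ring B once the face at C10 is chosen. The step also needs chemoselectivity for the alkene over insertion into the allylic C5–H bond (five-membered ring) and over carbenoid dimerisation, which the nucleophilic alkene, carboxylate ligands and slow addition favour; the C–H bonds next to the silyl ether oxygens are out of reach, since insertion at C19 would need a seven-membered ring.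

Step 15
Reactants: 21 cyclopropyl ketone
Product: 25 9(11)-en-8-one of the decalin (C20 methyl β on C10; 2α-OTBS; 19-OSiEt3), via lithium enolate 22 (not isolated), via Mannich base 23 (not isolated), via methiodide 24 (not isolated)
Conditions: Li, NH3 (l), THF, t-BuOH (1 equiv), −78 °C; isoprene; NH3 evaporated; CH2=NMe2+ I−, THF, −78 → 0 °C; then MeI, Et2O, rt; then NaHCO3 (aq), CH2Cl2, rt
Reagents that add atoms: N,N-dimethylmethyleneiminium iodide, C=[N+](C)C.[I-]
Why: Dissolving-metal reduction cleaves the cyclopropane bond that overlaps with the carbonyl π system (C9–C20, exocyclic to ring B), leaving C20 as the β-methyl group on C10 and the regiodefined C8–C9 lithium enolate. The enolate is aminomethylated at C9 with Eschenmoser's salt, and the Mannich base is methylated and eliminated to the exocyclic enone, so the C9 configuration is deliberately left open.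

Step 16
Reactants: 26 S-ethyl thioacetate
Product: 27 1-(ethylsulfanyl)-1-(trimethylsilyloxy)ethene
Conditions: LiN(i-Pr)2, THF, −78 °C; Me3SiCl
Reagents that add atoms: chlorotrimethylsilane, C[Si](C)(C)Cl
Why: Kinetic deprotonation of the thioester and O-silylation of its enolate give the ketene silyl thioacetal that serves as the C12–C13 nucleophile.

Step 17
Reactants: 25 9(11)-en-8-one; 27 1-(ethylsulfanyl)-1-(trimethylsilyloxy)ethene
Product: 29 8-oxo S-ethyl thioester (9α-H; chain C11–C12–C13 on C9 β), via silyl enol ether 28 (not isolated)
Conditions: Sc(OTf)3 (5 mol%), CH2Cl2, −78 °C; then Bu4NF, AcOH, THF, −78 °C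
Reagents that add atoms: none
Why: Mukaiyama–Michael addition at the exocyclic C11; the C8–C9 enolate released by fluoride is protonated on the α face, anti to the axial C20 methyl group, which gives 9α-H with the chain equatorial (β); this epimer is also the more stable one, so it is not eroded later.

Step 18
Reactants: 29 8-oxo thioester
Product: 30 8(17)-ene S-ethyl thioester
Conditions: Zn, CH2Br2, TiCl4, THF/CH2Cl2, 0 °C → rt
Reagents that add atoms: dibromomethane, BrCBr
Why: Takai–Lombardo methylenation of the hindered C8 ketone without base, so C9 keeps its configuration; thioesters and silyl ethers are inert to the reagent.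

Step 19
Reactants: 30 8(17)-ene thioester
Product: 31 2α-(tert-butyldimethylsilyloxy)-19-(triethylsilyloxy)-14,15-dinorlabd-8(17)-en-13-one
Conditions: Me2CuLi (from MeLi and CuI), Et2O, −78 → −40 °C
Reagents that add atoms: lithium dimethylcuprate, [Li+].C[Cu-]C
Why: Thioesters undergo acyl substitution with lithium dialkylcuprates and the ketone formed does not react further at low temperature, which installs C16 without touching alkene or silyl ethers.

Step 20
Reactants: 31 silyl-protected 13-ketone
Product: 32 2α-(tert-butyldimethylsilyloxy)-19-hydroxy-14,15-dinorlabd-8(17)-en-13-one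
Conditions: HF·pyridine, pyridine, THF, 0 °C
Reagents that add atoms: none
Why: Buffered HF·pyridine cleaves the primary triethylsilyl ether much faster than the secondary tert-butyldimethylsilyl ether.

Step 21
Reactants: 32 19-alcohol
Product: 33 19-acetoxy-2α-(tert-butyldimethylsilyloxy)-14,15-dinorlabd-8(17)-en-13-one
Conditions: Ac2O, pyridine, DMAP (cat.), CH2Cl2, rt
Reagents that add atoms: acetic anhydride, CC(=O)OC(C)=O
Why: DMAP-catalysed acylation; C19–OH is the only free hydroxyl at this stage, so no selectivity is needed.

Step 22
Reactants: 33 19-acetate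
Product: 34 19-acetoxy-2α-(tert-butyldimethylsilyloxy)-7α-hydroxy-14,15-dinorlabd-8(17)-en-13-one
Conditions: SeO2 (0.3 equiv), t-BuOOH, CH2Cl2, 0 °C → rt
Reagents that add atoms: tert-butyl hydroperoxide, CC(C)(C)OO (oxygen relayed by selenium dioxide, O=[Se]=O)
Why: Selenium dioxide allylic hydroxylation: ene reaction at C17 with removal of a C7 hydrogen, then [2,3]-sigmatropic shift, which returns the C8=C17 bond and places oxygen on C7 (CH2 is preferred over the hindered tertiary C9–H). Oxygen is delivered axially on the α face, away from the C20 methyl group, and the catalytic Sharpless conditions limit over-oxidation.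

Step 23
Reactants: 34 7α-alcohol
Product: 35 19-acetoxy-2α,7α-dihydroxy-14,15-dinorlabd-8(17)-en-13-one (CNP0139304.2)
Conditions: HF·pyridine, THF, 0 °C → rt
Reagents that add atoms: none
Why: Fluoride cleavage of the remaining secondary silyl ether under mildly acidic, non-nucleophilic conditions that leave the acetate, the allylic alcohol, the exocyclic alkene and the ketone untouched.

## Compound list

1 | cis,cis-cyclohexane-1,3,5-triol | O[C@@H]1C[C@H](O)C[C@H](O)C1 | starting material
2 | all-cis-5-(tert-butyldimethylsilyloxy)cyclohexane-1,3-diol (meso) | O[C@@H]1C[C@H](O)C[C@H](O[Si](C)(C)C(C)(C)C)C1 | intermediate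
3 | (1R,3S,5S)-3-hydroxy-5-(tert-butyldimethylsilyloxy)cyclohexyl acetate | CC(=O)O[C@@H]1C[C@H](O)C[C@H](O[Si](C)(C)C(C)(C)C)C1 | intermediate
4 | cis-3-acetoxy-5-(tert-butyldimethylsilyloxy)cyclohexanone (not isolated) | CC(=O)O[C@@H]1CC(=O)C[C@H](O[Si](C)(C)C(C)(C)C)C1 | intermediate
5 | (R)-5-(tert-butyldimethylsilyloxy)cyclohex-2-en-1-one | O=C1C=CC[C@@H](O[Si](C)(C)C(C)(C)C)C1 | intermediate
6 | (5R)-5-(tert-butyldimethylsilyloxy)-1-methylcyclohex-2-en-1-ol (C1 epimers) | CC1(O)C=CC[C@@H](O[Si](C)(C)C(C)(C)C)C1 | intermediate
7 | (S)-5-(tert-butyldimethylsilyloxy)-3-methylcyclohex-2-en-1-one | O=C1C=C(C)C[C@H](O[Si](C)(C)C(C)(C)C)C1 | intermediate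
8 | ring A trimethylsilyl enol ether (C10=C5; 2α-OTBS; 4α-methyl; 4β-CH2SiMe2Ph) | C[Si](C)(C)OC1=C[C@@](C)(C[Si](C)(C)c2ccccc2)C[C@H](O[Si](C)(C)C(C)(C)C)C1 | intermediate
9 | 5-(dimethylaminomethyl) ring A ketone, Mannich base (C5 epimers; not isolated) | CN(C)CC1C(=O)C[C@@H](O[Si](C)(C)C(C)(C)C)C[C@]1(C)C[Si](C)(C)c1ccccc1 | intermediate
10 | methiodide of 9 (not isolated) | C[N+](C)(C)CC1C(=O)C[C@@H](O[Si](C)(C)C(C)(C)C)C[C@]1(C)C[Si](C)(C)c1ccccc1.[I-] | intermediate
11 | 5-methylene ring A ketone (C10=O; C5=C6) | C=C1C(=O)C[C@@H](O[Si](C)(C)C(C)(C)C)C[C@]1(C)C[Si](C)(C)c1ccccc1 | intermediate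
12 | 1-(tert-butyldimethylsilyloxy)-1-methoxyethene | C=C(OC)O[Si](C)(C)C(C)(C)C | starting material
13 | C10 tert-butyldimethylsilyl enol ether of the Michael adduct (not isolated) | COC(=O)CCC1=C(O[Si](C)(C)C(C)(C)C)C[C@@H](O[Si](C)(C)C(C)(C)C)C[C@]1(C)C[Si](C)(C)c1ccccc1 | intermediate
14 | ring A keto ester (5α-H; 5β-CH2CH2CO2Me; 4β-CH2SiMe2Ph) | COC(=O)CC[C@@H]1C(=O)C[C@@H](O[Si](C)(C)C(C)(C)C)C[C@]1(C)C[Si](C)(C)c1ccccc1 | intermediate
15 | ring A hydroxy keto ester (19-OH) | COC(=O)CC[C@@H]1C(=O)C[C@@H](O[Si](C)(C)C(C)(C)C)C[C@]1(C)CO | intermediate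
16 | ring A keto ester with 19-OSiEt3 | COC(=O)CC[C@@H]1C(=O)C[C@@H](O[Si](C)(C)C(C)(C)C)C[C@]1(C)CO[Si](CC)(CC)CC | intermediate
17 | methyl ester with exocyclic C10=C20 | COC(=O)CC[C@@H]1C(=C)C[C@@H](O[Si](C)(C)C(C)(C)C)C[C@]1(C)CO[Si](CC)(CC)CC | intermediate
18 | C8 carboxylic acid | OC(=O)CC[C@@H]1C(=C)C[C@@H](O[Si](C)(C)C(C)(C)C)C[C@]1(C)CO[Si](CC)(CC)CC | intermediate
19 | isobutyl mixed carbonic anhydride of 18 (not isolated) | CC(C)COC(=O)OC(=O)CC[C@@H]1C(=C)C[C@@H](O[Si](C)(C)C(C)(C)C)C[C@]1(C)CO[Si](CC)(CC)CC | intermediate
20 | ring A methylenecyclohexane diazoketone | [N-]=[N+]=CC(=O)CC[C@@H]1C(=C)C[C@@H](O[Si](C)(C)C(C)(C)C)C[C@]1(C)CO[Si](CC)(CC)CC | intermediate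
21 | tricyclic cyclopropyl ketone (C9–C10–C20 ring; C8=O) | O=C1CC[C@H]2[C@@](C)(CO[Si](CC)(CC)CC)C[C@H](O[Si](C)(C)C(C)(C)C)C[C@@]23C[C@@H]13 | intermediate
22 | lithium C8–C9 enolate of the angularly methylated decalone (not isolated) | [Li]OC=1CC[C@H]2[C@@](C)(CO[Si](CC)(CC)CC)C[C@H](O[Si](C)(C)C(C)(C)C)C[C@]2(C)C=1 | intermediate
23 | 9-(dimethylaminomethyl)-8-ketone, Mannich base (C9 epimers; not isolated) | CN(C)CC1C(=O)CC[C@H]2[C@@](C)(CO[Si](CC)(CC)CC)C[C@H](O[Si](C)(C)C(C)(C)C)C[C@]12C | intermediate
24 | methiodide of 23 (not isolated) | C[N+](C)(C)CC1C(=O)CC[C@H]2[C@@](C)(CO[Si](CC)(CC)CC)C[C@H](O[Si](C)(C)C(C)(C)C)C[C@]12C.[I-] | intermediate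
25 | 9(11)-en-8-one (exocyclic enone) | C=C1C(=O)CC[C@H]2[C@@](C)(CO[Si](CC)(CC)CC)C[C@H](O[Si](C)(C)C(C)(C)C)C[C@]12C | intermediate
26 | S-ethyl thioacetate | CCSC(C)=O | starting material
27 | 1-(ethylsulfanyl)-1-(trimethylsilyloxy)ethene | C=C(SCC)O[Si](C)(C)C | intermediate
28 | C8 trimethylsilyl enol ether of the thioester adduct (not isolated) | CCSC(=O)CCC1=C(O[Si](C)(C)C)CC[C@H]2[C@@](C)(CO[Si](CC)(CC)CC)C[C@H](O[Si](C)(C)C(C)(C)C)C[C@]12C | intermediate
29 | 8-oxo S-ethyl thioester (9α-H) | CCSC(=O)CC[C@H]1C(=O)CC[C@H]2[C@@](C)(CO[Si](CC)(CC)CC)C[C@H](O[Si](C)(C)C(C)(C)C)C[C@]12C | intermediate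
30 | 8(17)-ene S-ethyl thioester | CCSC(=O)CC[C@H]1C(=C)CC[C@H]2[C@@](C)(CO[Si](CC)(CC)CC)C[C@H](O[Si](C)(C)C(C)(C)C)C[C@]12C | intermediate
31 | 2α-OTBS-19-OSiEt3-14,15-dinorlabd-8(17)-en-13-one | CC(=O)CC[C@H]1C(=C)CC[C@H]2[C@@](C)(CO[Si](CC)(CC)CC)C[C@H](O[Si](C)(C)C(C)(C)C)C[C@]12C | intermediate
32 | 2α-OTBS-19-hydroxy-14,15-dinorlabd-8(17)-en-13-one | CC(=O)CC[C@H]1C(=C)CC[C@H]2[C@@](C)(CO)C[C@H](O[Si](C)(C)C(C)(C)C)C[C@]12C | intermediate
33 | 19-acetoxy-2α-OTBS-14,15-dinorlabd-8(17)-en-13-one | CC(=O)CC[C@H]1C(=C)CC[C@H]2[C@@](C)(COC(C)=O)C[C@H](O[Si](C)(C)C(C)(C)C)C[C@]12C | intermediate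
34 | 19-acetoxy-2α-OTBS-7α-hydroxy-14,15-dinorlabd-8(17)-en-13-one | CC(=O)CC[C@H]1C(=C)[C@H](O)C[C@H]2[C@@](C)(COC(C)=O)C[C@H](O[Si](C)(C)C(C)(C)C)C[C@]12C | intermediate
35 | 19-acetoxy-2α,7α-dihydroxy-14,15-dinorlabd-8(17)-en-13-one (CNP0139304.2) | C=C1[C@H](O)C[C@H]2[C@@](C)(COC(C)=O)C[C@H](O)C[C@]2(C)[C@H]1CCC(C)=O | target

## Step count and least certain steps

Total: 23 steps. Longest linear sequence: 22 steps (1 → 35 through steps 1–15 and 17–23; step 16 is a one-step branch that makes 27).

**Step 14 (key step).** The carbenoid may insert into the allylic C5–H bond or add to the β face of the alkene, because both paths are intramolecular and the β face is shielded only by the C19 group. The fallback builds ring B by annulation and delivers the methylene group with a hydroxyl director; it sets out from 11 and returns at 21. Compound 11 and 2-(trimethylsilyloxy)propene (Sc(OTf)3, as in step 8) give the C10 trimethylsilyl enol ether F1, which Bu4NF/AcOH protonates to the 1,5-diketone F2 with 5α-H. Fleming–Tamao oxidation as in step 9 gives the 19-hydroxy diketone F3, and Et3SiCl gives the 19-triethylsilyl ether F4. Intramolecular aldol condensation of the methyl ketone onto C10 (pyrrolidine, AcOH, toluene, 60 °C) gives the 9(10)-en-8-one F5. LiBH(s-Bu)3 at −78 °C attacks the carbonyl equatorially and gives the pseudo-axial 8β-allylic alcohol F6. Et2Zn/CH2I2, directed by that hydroxyl to the β face, gives the cyclopropyl carbinol F7, and Dess–Martin oxidation of F7 gives 21.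

**Step 15.** Proton exchange between the lithium enolate and the amide or alkoxide bases may scramble the enolate regiochemistry, the ketone may be over-reduced, or aminomethylation at the hindered C9 may be incomplete. The fallback traps the enolate by Michael addition and sets C9 under thermodynamic control; it sets out from 21 and returns at 32. After the same Li/NH3 reduction, 3-(trimethylsilyl)but-3-en-2-one is added to the enolate to give the α-silyl 8,13-diketone F8. KF in methanol removes the silyl group to give the 8,13-diketone F9 as C9 epimers, mainly with the chain axial. Me3SiOCH2CH2OSiMe3 with catalytic Me3SiOTf at −78 °C ketalises only the unhindered C13 ketone, and NaOMe in methanol then equilibrates C9 to the equatorial chain, giving the 13-dioxolane 8-ketone F10. Ph3P=CH2 gives the 8(17)-ene ketal F11, and PPTS in aqueous acetone removes the dioxolane and the triethylsilyl ether to give 32.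

**Step 9.** The electrophilic peracid conditions may remove the C2 silyl ether, brominate the ketone at its α-position or start a Baeyer–Villiger oxidation of the C10 ketone. The fallback uses an alkoxysilane that is oxidised under nucleophilic, weakly basic conditions; it sets out from 7 and returns at 15. (i-PrO)Me2SiCH2MgCl with CuI and Me3SiCl gives the isopropoxysilyl enol ether F12. Dimethylmethyleneiminium chloride gives the Mannich base F13, MeI its methiodide F14, and NaHCO3 the 5-methylene ketone F15. Addition of 12 as in step 8 gives the silyl enol ether F16 and, after Bu4NF/AcOH, the isopropoxysilyl keto ester F17. Tamao oxidation (H2O2, KF, KHCO3, THF/MeOH) converts F17 into 15.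

**Step 22.** The allylic alcohol may be over-oxidised to the enone, oxidation may take place at C9, or facial selectivity may be poor, because the reagent discriminates only through the shape of ring B. The fallback installs the C7 oxygen by enolate oxidation before the alkene exists; it sets out from 25 and returns at 35. Deprotonation of 25 at C7 with LiN(SiMe3)2 at −78 °C and oxidation with 2-(phenylsulfonyl)-3-phenyloxaziridine (axial attack on the α face) give the 7α-hydroxy enone F18, which t-BuMe2SiOTf/2,6-lutidine converts into the 7α-silyl ether F19. Addition of 27 as in step 17 gives the silyl enol ether F20 and, after protonation, the 8-oxo thioester F21. Zn/CH2Br2/TiCl4 gives the 8(17)-ene thioester F22, and Me2CuLi the methyl ketone F23. Buffered HF·pyridine gives the 19-alcohol F24, Ac2O the 19-acetate F25, and HF·pyridine removes both secondary silyl ethers of F25 to give 35.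

**Step 2.** The enzyme may acetylate the other enantiotopic hydroxyl, which would carry the whole route into the mirror-image series. The fallback changes the way the methyl group is introduced so that the other enone converges on the same 7; it sets out from 2 and returns at 7. The mirror-image monoacetate F26 is oxidised and eliminated as in step 3, through the acetoxy ketone F27, to the (S)-5-silyloxy enone F28. Me2CuLi with Me3SiCl adds the methyl group to the β-carbon, trans to the silyloxy group, and gives the trimethylsilyl enol ether F29. Saegusa–Ito dehydrogenation with Pd(OAc)2 in MeCN gives 7, because keeping the carbonyl in place leads from the (S)-enone to the same enantiomer that 1,2-addition and transposition give from the (R)-enone.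

## Further compounds

F1 | step 14 | C10 trimethylsilyl enol ether of the acetone Michael adduct of 11 | CC(=O)CCC1=C(O[Si](C)(C)C)C[C@@H](O[Si](C)(C)C(C)(C)C)C[C@]1(C)C[Si](C)(C)c1ccccc1
F2 | step 14 | ring A 1,5-diketone (5α-H; 4β-CH2SiMe2Ph) | CC(=O)CC[C@@H]1C(=O)C[C@@H](O[Si](C)(C)C(C)(C)C)C[C@]1(C)C[Si](C)(C)c1ccccc1
F3 | step 14 | 19-hydroxy 1,5-diketone | CC(=O)CC[C@@H]1C(=O)C[C@@H](O[Si](C)(C)C(C)(C)C)C[C@]1(C)CO
F4 | step 14 | 19-triethylsilyloxy 1,5-diketone | CC(=O)CC[C@@H]1C(=O)C[C@@H](O[Si](C)(C)C(C)(C)C)C[C@]1(C)CO[Si](CC)(CC)CC
F5 | step 14 | bicyclic 9(10)-en-8-one | O=C1CC[C@H]2[C@@](C)(CO[Si](CC)(CC)CC)C[C@H](O[Si](C)(C)C(C)(C)C)CC2=C1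
F6 | step 14 | 8β-hydroxy-9(10)-ene | O[C@H]1CC[C@H]2[C@@](C)(CO[Si](CC)(CC)CC)C[C@H](O[Si](C)(C)C(C)(C)C)CC2=C1
F7 | step 14 | 8β-hydroxy C9–C10–C20 cyclopropane | O[C@H]1CC[C@H]2[C@@](C)(CO[Si](CC)(CC)CC)C[C@H](O[Si](C)(C)C(C)(C)C)C[C@@]23C[C@@H]13
F8 | step 15 | 12-(trimethylsilyl)-8,13-diketone (C9 and C12 epimers) | CC(=O)C(CC1C(=O)CC[C@H]2[C@@](C)(CO[Si](CC)(CC)CC)C[C@H](O[Si](C)(C)C(C)(C)C)C[C@]12C)[Si](C)(C)C
F9 | step 15 | 8,13-diketone (C9 epimers) | CC(=O)CCC1C(=O)CC[C@H]2[C@@](C)(CO[Si](CC)(CC)CC)C[C@H](O[Si](C)(C)C(C)(C)C)C[C@]12C
F10 | step 15 | 13-dioxolane 8-ketone (9α-H) | CC1(CC[C@H]2C(=O)CC[C@H]3[C@@](C)(CO[Si](CC)(CC)CC)C[C@H](O[Si](C)(C)C(C)(C)C)C[C@]23C)OCCO1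
F11 | step 15 | 13-dioxolane 8(17)-ene | CC1(CC[C@H]2C(=C)CC[C@H]3[C@@](C)(CO[Si](CC)(CC)CC)C[C@H](O[Si](C)(C)C(C)(C)C)C[C@]23C)OCCO1
F12 | step 9 | ring A trimethylsilyl enol ether with 4β-CH2SiMe2(Oi-Pr) | C[Si](C)(C)OC1=C[C@@](C)(C[Si](C)(C)OC(C)C)C[C@H](O[Si](C)(C)C(C)(C)C)C1
F13 | step 9 | isopropoxysilyl Mannich base (C5 epimers) | CN(C)CC1C(=O)C[C@@H](O[Si](C)(C)C(C)(C)C)C[C@]1(C)C[Si](C)(C)OC(C)C
F14 | step 9 | methiodide of F13 | C[N+](C)(C)CC1C(=O)C[C@@H](O[Si](C)(C)C(C)(C)C)C[C@]1(C)C[Si](C)(C)OC(C)C.[I-]
F15 | step 9 | isopropoxysilyl 5-methylene ketone | C=C1C(=O)C[C@@H](O[Si](C)(C)C(C)(C)C)C[C@]1(C)C[Si](C)(C)OC(C)C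
F16 | step 9 | isopropoxysilyl C10 silyl enol ether of the Michael adduct | COC(=O)CCC1=C(O[Si](C)(C)C(C)(C)C)C[C@@H](O[Si](C)(C)C(C)(C)C)C[C@]1(C)C[Si](C)(C)OC(C)C
F17 | step 9 | isopropoxysilyl keto ester (5α-H) | COC(=O)CC[C@@H]1C(=O)C[C@@H](O[Si](C)(C)C(C)(C)C)C[C@]1(C)C[Si](C)(C)OC(C)C
F18 | step 22 | 7α-hydroxy-9(11)-en-8-one | C=C1C(=O)[C@H](O)C[C@H]2[C@@](C)(CO[Si](CC)(CC)CC)C[C@H](O[Si](C)(C)C(C)(C)C)C[C@]12C
F19 | step 22 | 7α-(tert-butyldimethylsilyloxy)-9(11)-en-8-one | C=C1C(=O)[C@H](O[Si](C)(C)C(C)(C)C)C[C@H]2[C@@](C)(CO[Si](CC)(CC)CC)C[C@H](O[Si](C)(C)C(C)(C)C)C[C@]12C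
F20 | step 22 | 7α-silyloxy C8 trimethylsilyl enol ether thioester | CCSC(=O)CCC1=C(O[Si](C)(C)C)[C@H](O[Si](C)(C)C(C)(C)C)C[C@H]2[C@@](C)(CO[Si](CC)(CC)CC)C[C@H](O[Si](C)(C)C(C)(C)C)C[C@]12C
F21 | step 22 | 7α-silyloxy 8-oxo thioester (9α-H) | CCSC(=O)CC[C@H]1C(=O)[C@H](O[Si](C)(C)C(C)(C)C)C[C@H]2[C@@](C)(CO[Si](CC)(CC)CC)C[C@H](O[Si](C)(C)C(C)(C)C)C[C@]12C
F22 | step 22 | 7α-silyloxy 8(17)-ene thioester | CCSC(=O)CC[C@H]1C(=C)[C@H](O[Si](C)(C)C(C)(C)C)C[C@H]2[C@@](C)(CO[Si](CC)(CC)CC)C[C@H](O[Si](C)(C)C(C)(C)C)C[C@]12C
F23 | step 22 | 2α,7α-bis(silyloxy)-19-OSiEt3 13-ketone | CC(=O)CC[C@H]1C(=C)[C@H](O[Si](C)(C)C(C)(C)C)C[C@H]2[C@@](C)(CO[Si](CC)(CC)CC)C[C@H](O[Si](C)(C)C(C)(C)C)C[C@]12C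
F24 | step 22 | 2α,7α-bis(silyloxy)-19-hydroxy 13-ketone | CC(=O)CC[C@H]1C(=C)[C@H](O[Si](C)(C)C(C)(C)C)C[C@H]2[C@@](C)(CO)C[C@H](O[Si](C)(C)C(C)(C)C)C[C@]12C
F25 | step 22 | 19-acetoxy-2α,7α-bis(silyloxy) 13-ketone | CC(=O)CC[C@H]1C(=C)[C@H](O[Si](C)(C)C(C)(C)C)C[C@H]2[C@@](C)(COC(C)=O)C[C@H](O[Si](C)(C)C(C)(C)C)C[C@]12C
F26 | step 2 | (1S,3R,5R)-3-hydroxy-5-(tert-butyldimethylsilyloxy)cyclohexyl acetate | CC(=O)O[C@H]1C[C@@H](O)C[C@@H](O[Si](C)(C)C(C)(C)C)C1
F27 | step 2 | mirror-image cis-3-acetoxy-5-(tert-butyldimethylsilyloxy)cyclohexanone | CC(=O)O[C@H]1CC(=O)C[C@@H](O[Si](C)(C)C(C)(C)C)C1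
F28 | step 2 | (S)-5-(tert-butyldimethylsilyloxy)cyclohex-2-en-1-one | O=C1C=CC[C@H](O[Si](C)(C)C(C)(C)C)C1
F29 | step 2 | trans-3-methyl-5-(tert-butyldimethylsilyloxy)-1-(trimethylsilyloxy)cyclohex-1-ene | C[C@@H]1C=C(O[Si](C)(C)C)C[C@@H](O[Si](C)(C)C(C)(C)C)C1
A1 | alternative 1 | 8-phenylmenthyl (6E,10E)-2,6,10-trimethyl-13-(2-methyl-1,3-dioxolan-2-yl)-3-oxotrideca-6,10-dienoate | CC(C(=O)O[C@@H]1C[C@H](C)CC[C@H]1C(C)(C)c1ccccc1)C(=O)CC/C(C)=C/CC/C(C)=C/CCC1(C)OCCO1
A2 | alternative 1 | 8-phenylmenthyl 13,13-ethylenedioxy-3-oxo-14,15-dinorlabd-8(17)-en-19-oate | C=C1CC[C@H]2[C@@](C)(C(=O)O[C@@H]3C[C@H](C)CC[C@H]3C(C)(C)c3ccccc3)C(=O)CC[C@]2(C)[C@H]1CCC1(C)OCCO1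
A3 | alternative 2 | ring B ketone with (Z)-3-iodoallyl group on C10 and 3-(silyloxy)prop-1-en-2-yl group on C5 | O=C1CC[C@@H](C(=C)CO[Si](C)(C)C(C)(C)C)[C@](C)(C/C=C\I)[C@H]1CCC1(C)OCCO1
A4 | alternative 2 | 19-(tert-butyldimethylsilyloxy)-13,13-ethylenedioxy-14,15,17-trinorlabd-2-en-8-one | O=C1CC[C@H]2[C@@](C)(CO[Si](C)(C)C(C)(C)C)C=CC[C@]2(C)[C@H]1CCC1(C)OCCO1
A5 | alternative 3 | 2,2-dimethyl-1,3-dioxin-4-one joined through C6–C7 to C5 of ring A bearing 10α-vinyl and 10β-methyl | O=C1C=C(CC[C@@H]2[C@@](C)(C=C)C[C@@H](O[Si](C)(C)C(C)(C)C)C[C@]2(C)CO[Si](CC)(CC)CC)OC(C)(C)O1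
A6 | alternative 3 | methyl 2α-(tert-butyldimethylsilyloxy)-8-oxo-19-(triethylsilyloxy)-14,15,16,17-tetranorlabdan-13-oate | O=C1CC[C@H]2[C@@](C)(CO[Si](CC)(CC)CC)C[C@H](O[Si](C)(C)C(C)(C)C)C[C@]2(C)[C@H]1CCC(=O)OC
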